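C3-OH is traced back to the 3-ketone and then to a C3=C4 methyl enol ether. The C4-C5 bond is cut next, so that C5 returns to oxygen as the carbon of a methyl acetal on O1, and the C5-O1 acetal bond then divides the molecule into an (S)-propargylic alcohol and a dihydrobenzofuran-5-carbaldehyde dimethyl acetal. (Locants: oxolane O1, C2 benzyl, C3 OH, C4 CH2OH, C5 aryl; dihydrobenzofuran O1', C2' aryl, C3' CH2OH.)
The dihydrobenzofuran half is cut at C2'-C3' (carbenoid C-H insertion), at aryl-C3' (arylation of ethyl diazoacetate) and at the phenol O-CH2 bond (Mitsunobu), which leads to vanillin and 5-iodovanillin. The alcohol half is cut at the acyl-alkyne bond, which leads to homovanillic acid and a silylated propargyl alcohol.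
Enabling feature: O1 joins C2 and C5. C5 bears an aryl ring whose dihydrobenzofuran oxygen O1' stands para to it and stabilises an O1=C5 oxocarbenium ion. C3 (oxygenated) and C4 (carbon-branched) together are a masked enol. C5 can therefore be hung on O1 as an acetal carbon and then passed from the methoxy oxygen to C4 of an enol ether generated from the C3-C4 alkyne.
Forward order: dihydrobenzofuran ring first (step 10), C-O union of the halves as a mixed acetal (step 13), oxolane ring last (step 14), then adjustment of C4 and C3 and release of the phenols.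
Stereochemistry: C2 comes from asymmetric transfer hydrogenation of the ynone, C5 forms cis to C2 in the rearrangement, C4 is set by equilibration of the 3-ketone to 4,5-trans, and C3 by hydride delivered from the C4 CH2OH group. C2'/C3' arise as the kinetic cis pair from a chiral dirhodium catalyst and are kept by holding base away from the ester and freeing the para-phenol only in the last step.
Key step: step 14

Reading of the target: the oxolane is (2S,3S,4S,5S), with benzyl, OH and aryl on one face and CH2OH on the other. The dihydrobenzofuran is (2'R,3'R), which is 2',3'-cis.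
Assumption: Rh2(S-PTTL)4 is taken to give the 2'R series, as it does with simpler 2-(benzyloxy)phenyl diazoacetates; if the sense were reversed on this substrate, Rh2(R-PTTL)4 would be used with nothing else changed.
Abbreviations in names: ArT = 3-methoxy-4-(triisopropylsilyloxy)phenyl. DBF-TBS = (2R,3R)-3-[(tert-butyldimethylsilyloxy)methyl]-7-methoxy-2-ArT-2,3-dihydro-1-benzofuran-5-yl (2,3-cis). DBF-OH = the same group with a free 3-CH2OH.

Step 1
Reactants: 1 homovanillic acid
Product: 3 2-(4-hydroxy-3-methoxyphenyl)-N-methoxy-N-methylacetamide, via homovanilloyl imidazolide 2 (not isolated)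
Conditions: CDI (1.1 equiv), THF, rt; then MeNH(OMe)·HCl (1.3 equiv), rt
Reagents that add atoms: N,O-dimethylhydroxylamine hydrochloride CNOC.Cl; 1,1'-carbonyldiimidazole O=C(n1ccnc1)n1ccnc1 (imidazolyl group of 2 only)
Why: Weinreb amide synthesis through the acyl imidazolide, in which the carboxylic acid is activated much faster than the hydrogen-bonded guaiacol OH and the imidazolide is then opened by the hydroxylamine, so no phenol protection is needed at this stage.

Step 2
Reactants: 3 2-(4-hydroxy-3-methoxyphenyl)-N-methoxy-N-methylacetamide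
Product: 4 N-methoxy-N-methyl-2-ArT-acetamide (O-TIPS Weinreb amide)
Conditions: TIPSCl, imidazole, DMF, rt
Reagents that add atoms: triisopropylsilyl chloride CC(C)[Si](Cl)(C(C)C)C(C)C
Why: Standard imidazole-promoted silylation of a phenol, the aryl TIPS ether being chosen because it withstands the organolithium, hydride, Lewis-acid and mild aqueous-acid steps ahead yet falls to fluoride within minutes.

Step 3
Reactants: 4 O-TIPS Weinreb amide; 5 tert-butyldimethyl(prop-2-yn-1-yloxy)silane
Product: 7 5-(tert-butyldimethylsilyloxy)-1-ArT-pent-3-yn-2-one (benzyl ynone), via lithium acetylide 6 (not isolated)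
Conditions: 5 (1.3 equiv), n-BuLi (1.25 equiv), THF, −78 °C; then 4, −78 to −20 °C; AcOH quench at −78 °C
Reagents that add atoms: n-butyllithium [Li]CCCC (lithium of 6 only)
Why: Weinreb ketone synthesis, in which the lithium acetylide adds once to give a chelated tetrahedral adduct that cannot over-add, and the cold acidic quench releases the enolisable benzyl ynone without base-induced isomerisation to an allenyl ketone.

Step 4
Reactants: 7 benzyl ynone
Product: 8 (2S)-5-(tert-butyldimethylsilyloxy)-1-ArT-pent-3-yn-2-ol
Conditions: Ru[(S,S)-TsNCH(Ph)CH(Ph)NH](p-cymene) (2 mol %), i-PrOH, rt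
Reagents that add atoms: none
Why: Noyori asymmetric transfer hydrogenation of an alkynyl ketone, in which the (S,S)-configured amido-ruthenium catalyst tells the alkynyl from the sp3 CH2Ar substituent and delivers hydride to the face that gives the (S)-carbinol (the future C2), under neutral conditions that touch neither the triple bond nor the acidic benzylic CH2.

Step 5
Reactants: 9 vanillin
Product: 10 3-methoxy-4-(triisopropylsilyloxy)benzaldehyde
Conditions: TIPSCl, imidazole, DMF, rt
Reagents that add atoms: triisopropylsilyl chloride CC(C)[Si](Cl)(C(C)C)C(C)C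
Why: Standard imidazole-promoted silylation of the phenol, which blocks quinone methide formation in the benzylic intermediates that follow.

Step 6
Reactants: 10 3-methoxy-4-(triisopropylsilyloxy)benzaldehyde
Product: 11 ArT-methanol (O-TIPS vanillyl alcohol)
Conditions: NaBH4, MeOH, 0 °C
Reagents that add atoms: none
Why: Chemoselective borohydride reduction of an aromatic aldehyde, to which the aryl silyl ether is inert at 0 °C.

Step 7
Reactants: 11 O-TIPS vanillyl alcohol; 12 5-iodovanillin
Product: 13 3-iodo-5-methoxy-4-(ArT-methoxy)benzaldehyde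
Conditions: PPh3, DIAD, THF, 0 °C to rt
Reagents that add atoms: none
Why: Mitsunobu etherification, well suited here because the phenol of 12 is made acidic by its para-formyl and ortho-iodo groups while the primary benzylic alcohol is activated in situ, so that the unstable para-silyloxybenzyl halide is never needed.

Step 8
Reactants: 13 3-iodo-5-methoxy-4-(ArT-methoxy)benzaldehyde
Product: 14 5-(dimethoxymethyl)-1-iodo-3-methoxy-2-(ArT-methoxy)benzene
Conditions: HC(OMe)3 (3 equiv), PPTS (5 mol %), MeOH, rt; Et3N quench
Reagents that add atoms: trimethyl orthoformate COC(OC)OC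
Why: Acid-catalysed acetalisation driven by the orthoformate as water scavenger, with a catalyst mild enough for the aryl silyl ether and the electron-rich benzyl aryl ether, installs the very group that later supplies the acetal carbon C5.

Step 9
Reactants: 14 iodoaryl dimethyl acetal; 15 ethyl diazoacetate
Product: 16 ethyl 2-diazo-2-[5-(dimethoxymethyl)-3-methoxy-2-(ArT-methoxy)phenyl]acetate
Conditions: Pd(PPh3)4 (5 mol %), Ag2CO3 (0.5 equiv), Et3N (1.3 equiv), toluene, rt
Reagents that add atoms: none
Why: Palladium-catalysed cross-coupling of an aryl iodide with the C-H bond of a diazoacetate, which runs by oxidative addition to zerovalent palladium, silver-assisted iodide abstraction with deprotonative palladation of the diazo carbon and reductive elimination at room temperature, where the diazo group is retained and acetal, silyl ether and benzyl ether are inert.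

Step 10
Reactants: 16 aryldiazoacetate
Product: 17 ethyl (2R,3S)-5-(dimethoxymethyl)-7-methoxy-2-ArT-2,3-dihydro-1-benzofuran-3-carboxylate (2,3-cis)
Conditions: Rh2(S-PTTL)4 (1 mol %; PTTL = N-phthaloyl-tert-leucinate), toluene, −60 °C
Reagents that add atoms: none
Why: Intramolecular 1,5 C-H insertion of a donor/acceptor dirhodium carbenoid into the ether-activated, electron-rich benzylic CH2 is an established route to cis-2-aryl-2,3-dihydrobenzofuran-3-carboxylates, the concerted insertion at low temperature giving the kinetic cis pair and the chiral carboxylate ligands selecting one enantiotopic C-H bond, which sets C2' (R) and C3' (S in the ester) together.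

Step 11
Reactants: 17 cis-dihydrobenzofuran ester
Product: 18 [(2R,3R)-5-(dimethoxymethyl)-7-methoxy-2-ArT-2,3-dihydro-1-benzofuran-3-yl]methanol (2,3-cis)
Conditions: i-Bu2AlH (3 equiv), CH2Cl2, −78 to −40 °C; aq potassium sodium tartrate
Reagents that add atoms: none
Why: Ester-to-alcohol reduction by a Lewis-acidic, non-basic hydride at low temperature avoids enolisation of the doubly activated C3'-H, so the cis relation is kept (the descriptor becomes 3'R only through the CIP priorities), and the acetal is not attacked in this temperature range.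

Step 12
Reactants: 18 cis-dihydrobenzofuran alcohol
Product: 19 (2R,3R)-3-[(tert-butyldimethylsilyloxy)methyl]-5-(dimethoxymethyl)-7-methoxy-2-ArT-2,3-dihydro-1-benzofuran (2,3-cis; DBF-TBS carbaldehyde dimethyl acetal)
Conditions: TBSCl, imidazole, CH2Cl2, rt
Reagents that add atoms: tert-butyldimethylsilyl chloride CC(C)(C)[Si](C)(C)Cl
Why: Standard silylation of a primary alcohol, and once the ester is gone C3'-H is no longer acidic, so imidazole is harmless to the cis ring.

Step 13
Reactants: 19 DBF-TBS carbaldehyde dimethyl acetal; 8 (S)-propargylic alcohol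
Product: 21 methyl (2S)-5-(tert-butyldimethylsilyloxy)-1-ArT-pent-3-yn-2-yl acetal of DBF-TBS carbaldehyde (both epimers at the acetal carbon), via N-(alpha-methoxybenzyl)collidinium triflate 20 (not isolated)
Conditions: 19 (1.3 equiv), Et3SiOTf (1.25 equiv), 2,4,6-collidine (3 equiv), CH2Cl2, 0 °C; then 8 (1.0 equiv), 0 °C to rt; Et3N-deactivated silica
Reagents that add atoms: 2,4,6-collidine Cc1cc(C)nc(C)c1 and triethylsilyl triflate CC[Si](CC)(CC)OS(=O)(=O)C(F)(F)F (atoms found in 20 only)
Why: Silyl triflate and collidine activation of a dimethyl acetal is a known way to mixed acetals: one methoxy group leaves as Et3SiOMe, the aryl-stabilised oxocarbenium ion is stored as the collidinium salt 20 and this mild electrophile is displaced by the secondary alcohol in a weakly basic medium, which spares all silyl ethers, prevents Friedel-Crafts capture by the benzyl ring and stops after one exchange, while the new acetal centre forms as both epimers without consequence because it becomes planar in step 14.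

Step 14
Reactants: 21 alkynyl mixed acetal
Product: 22 (2S,5R)-2-(ArT-methyl)-4-[(tert-butyldimethylsilyloxy)methyl]-5-(DBF-TBS)-3-methoxy-2,5-dihydrofuran (2,5-cis)
Conditions: (C6F5)3PAuCl (5 mol %), AgSbF6 (5 mol %), 2,6-di-tert-butylpyridine (10 mol %), 4 Å MS, CH2Cl2, −20 °C to rt
Reagents that add atoms: none
Why: Proposed new method: cationic monovalent gold binds the alkyne, the acetal methoxy oxygen attacks the proximal alkyne carbon C3 in a 5-exo-dig mode to give a 1,3-dioxolanium ion bearing an exocyclic vinylgold, and the bond between that oxygen and the acetal carbon C5 then breaks because the O1=C5 oxocarbenium ion is stabilised by the aryl ring through its para oxygen O1'. The aurated enol ether carbon C4 adds to C5 and gold departs, which forms the C4-C5 bond, leaves the C3=C4 methyl enol ether and closes the oxolane ring O1-C2-C3-C4-C5 in a 5-(enol-endo)-endo-trig mode, the mode that also operates in the aluminium-promoted Petasis-Ferrier rearrangement of 4-alkylidene-1,3-dioxolanes. The closest known reaction types are the gold-catalysed carboalkoxylation of ortho-alkynylbenzyl ethers and acetals to indenyl ethers (same alkoxy transfer, five-membered carbocycle) and the gold-catalysed formal Petasis-Ferrier reaction of homopropargylic mixed acetals of terminal alkynes to 4-alkoxydihydropyrans, so what is new is the oxolane closure from a propargylic acetal of an internal alkyne. The only new stereocentre, C5, is controlled by C2, since both acetal epimers converge on one planar (E)-oxocarbenium ion that should close through an envelope with the C2 benzyl and C5 aryl groups pseudo-equatorial and the small C2-H turned towards the C5 substituent, which gives the 2,5-cis ring (5R by the CIP priorities of the enol ether, the same spatial arrangement as 5S in the target). The step needs regioselectivity for oxygen attack at C3, which the substrate secures because attack at C4 (6-endo-dig) could only end in an oxetane and should revert, while both alkyne carbons carry an oxygenated carbon so that no electronic bias opposes the kinetically favoured 5-exo path. It also needs chemoselectivity for C4 over the electron-rich benzyl ring as nucleophile (oxa-Pictet-Spengler closure or hydroarylation), secured by the far higher nucleophilicity of the vinylgold enol ether born next to C5 and by the hindered pyridine and sieves, which keep Brønsted acid from ionising the acetal on its own and spare the silyl ethers and the cis-dihydrobenzofuran.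

Step 15
Reactants: 22 2,5-cis-3-methoxy-2,5-dihydrofuran
Product: 25 (2S,4R,5S)-2-(ArT-methyl)-4-(hydroxymethyl)-5-(DBF-OH)-oxolan-3-one (2,5-cis 4,5-trans keto diol), via all-cis bis-TBS ketone 23 (not isolated), via 4-epi keto diol 24 (not isolated)
Conditions: p-TsOH·H2O (0.2 equiv), THF-H2O (10:1), rt; then KOAc (3 equiv), MeOH, rt
Reagents that add atoms: water O
Why: Acid hydrolysis of the enol ether (C-protonation at C4 from the face away from the C5 aryl group, then loss of methanol) and solvolysis of the two primary TBS ethers are standard and leave the acid-stable aryl TIPS ethers, and acetate-buffered enolisation then moves C4 from the crowded all-cis array to the thermodynamic 4,5-trans (4R) arrangement, in which 2,5-cis is also the preferred relation so that C2 is not endangered, without the strong base that would trigger retro-aldol loss of formaldehyde or dehydration.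

Step 16
Reactants: 25 2,5-cis 4,5-trans keto diol
Product: 26 (2S,3S,4S,5S)-2-(ArT-methyl)-4-(hydroxymethyl)-5-(DBF-OH)-oxolan-3-ol (bis-TIPS triol)
Conditions: Me4NBH(OAc)3 (6 equiv), MeCN-AcOH (1:1), −30 to −20 °C; aq potassium sodium tartrate
Reagents that add atoms: none
Why: Evans-Saksena hydroxyl-directed reduction, in which the C4 CH2OH group exchanges for acetate on boron and the resulting alkoxydiacetoxyborohydride, the only species reactive enough to reduce a ketone under these conditions, hands its hydride through a six-membered transition state to the face of C3 on which the CH2OH stands, so that the new hydroxyl group ends up trans to CH2OH and cis to the benzyl group (3S).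

Step 17
Reactants: 26 bis-TIPS triol
Product: 27 (2S,3S,4S,5S)-2-(4-hydroxy-3-methoxybenzyl)-5-[(2R,3R)-2-(4-hydroxy-3-methoxyphenyl)-3-(hydroxymethyl)-7-methoxy-2,3-dihydro-1-benzofuran-5-yl]-4-(hydroxymethyl)oxolan-3-ol (CNP0179668.1)
Conditions: n-Bu4NF (2.5 equiv), AcOH (3 equiv), THF, 0 °C
Reagents that add atoms: none
Why: Fluoride cleavage of aryl silyl ethers is fast at 0 °C, and with acetic acid present the liberated phenols are never held as phenoxides, which shuts off the quinone methide ring-opening by which the cis C2'-O1' bond could epimerise to the trans series.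

Compound list
1 | homovanillic acid | COc1cc(CC(=O)O)ccc1O | starting material
2 | homovanilloyl imidazolide | COc1cc(CC(=O)n2ccnc2)ccc1O | intermediate
3 | 2-(4-hydroxy-3-methoxyphenyl)-N-methoxy-N-methylacetamide | COc1cc(CC(=O)N(C)OC)ccc1O | intermediate
4 | N-methoxy-N-methyl-2-[3-methoxy-4-(triisopropylsilyloxy)phenyl]acetamide | COc1cc(CC(=O)N(C)OC)ccc1O[Si](C(C)C)(C(C)C)C(C)C | intermediate
5 | tert-butyldimethyl(prop-2-yn-1-yloxy)silane | C#CCO[Si](C)(C)C(C)(C)C | starting material
6 | lithium 3-(tert-butyldimethylsilyloxy)prop-1-yn-1-ide | [Li]C#CCO[Si](C)(C)C(C)(C)C | intermediate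
7 | 5-(tert-butyldimethylsilyloxy)-1-[3-methoxy-4-(triisopropylsilyloxy)phenyl]pent-3-yn-2-one | COc1cc(CC(=O)C#CCO[Si](C)(C)C(C)(C)C)ccc1O[Si](C(C)C)(C(C)C)C(C)C | intermediate
8 | (2S)-5-(tert-butyldimethylsilyloxy)-1-[3-methoxy-4-(triisopropylsilyloxy)phenyl]pent-3-yn-2-ol | COc1cc(C[C@@H](C#CCO[Si](C)(C)C(C)(C)C)O)ccc1O[Si](C(C)C)(C(C)C)C(C)C | intermediate
9 | vanillin | COc1cc(C=O)ccc1O | starting material
10 | 3-methoxy-4-(triisopropylsilyloxy)benzaldehyde | COc1cc(C=O)ccc1O[Si](C(C)C)(C(C)C)C(C)C | intermediate
11 | [3-methoxy-4-(triisopropylsilyloxy)phenyl]methanol | COc1cc(CO)ccc1O[Si](C(C)C)(C(C)C)C(C)C | intermediate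
12 | 5-iodovanillin (4-hydroxy-3-iodo-5-methoxybenzaldehyde) | COc1cc(C=O)cc(I)c1O | starting material
13 | 3-iodo-5-methoxy-4-{[3-methoxy-4-(triisopropylsilyloxy)benzyl]oxy}benzaldehyde | COc1cc(C=O)cc(I)c1OCc1ccc(O[Si](C(C)C)(C(C)C)C(C)C)c(OC)c1 | intermediate
14 | dimethyl acetal of 13 | COc1cc(C(OC)OC)cc(I)c1OCc1ccc(O[Si](C(C)C)(C(C)C)C(C)C)c(OC)c1 | intermediate
15 | ethyl diazoacetate | CCOC(=O)C=[N+]=[N-] | starting material
16 | ethyl 2-diazo-2-[5-(dimethoxymethyl)-3-methoxy-2-{[3-methoxy-4-(triisopropylsilyloxy)benzyl]oxy}phenyl]acetate | COc1cc(C(OC)OC)cc(C(=[N+]=[N-])C(=O)OCC)c1OCc1ccc(O[Si](C(C)C)(C(C)C)C(C)C)c(OC)c1 | intermediate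
17 | ethyl (2R,3S)-cis-5-(dimethoxymethyl)-7-methoxy-2-[3-methoxy-4-(triisopropylsilyloxy)phenyl]-2,3-dihydro-1-benzofuran-3-carboxylate | COC(OC)c1cc(OC)c2c(c1)[C@H](C(=O)OCC)[C@H](c1ccc(O[Si](C(C)C)(C(C)C)C(C)C)c(OC)c1)O2 | intermediate
18 | (2R,3R)-cis 3-hydroxymethyl analogue of 17 | COC(OC)c1cc(OC)c2c(c1)[C@H](CO)[C@H](c1ccc(O[Si](C(C)C)(C(C)C)C(C)C)c(OC)c1)O2 | intermediate
19 | (2R,3R)-cis 3-(TBS-oxymethyl) dihydrobenzofuran-5-carbaldehyde dimethyl acetal | COC(OC)c1cc(OC)c2c(c1)[C@H](CO[Si](C)(C)C(C)(C)C)[C@H](c1ccc(O[Si](C(C)C)(C(C)C)C(C)C)c(OC)c1)O2 | intermediate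
20 | 1-[(DBF-TBS)(methoxy)methyl]-2,4,6-trimethylpyridinium triflate | COC(c1cc(OC)c2c(c1)[C@H](CO[Si](C)(C)C(C)(C)C)[C@H](c1ccc(O[Si](C(C)C)(C(C)C)C(C)C)c(OC)c1)O2)[n+]1c(C)cc(C)cc1C.[O-]S(=O)(=O)C(F)(F)F | intermediate
21 | alkynyl mixed acetal (acetal carbon as both epimers) | COc1cc(C[C@@H](C#CCO[Si](C)(C)C(C)(C)C)OC(OC)c2cc(OC)c3c(c2)[C@H](CO[Si](C)(C)C(C)(C)C)[C@H](c2ccc(O[Si](C(C)C)(C(C)C)C(C)C)c(OC)c2)O3)ccc1O[Si](C(C)C)(C(C)C)C(C)C | intermediate
22 | (2S,5R)-2,5-cis-3-methoxy-2,5-dihydrofuran | COc1cc(C[C@@H]2O[C@H](c3cc(OC)c4c(c3)[C@H](CO[Si](C)(C)C(C)(C)C)[C@H](c3ccc(O[Si](C(C)C)(C(C)C)C(C)C)c(OC)c3)O4)C(CO[Si](C)(C)C(C)(C)C)=C2OC)ccc1O[Si](C(C)C)(C(C)C)C(C)C | intermediate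
23 | (2S,4S,5S) all-cis bis-TBS oxolan-3-one | COc1cc(C[C@@H]2O[C@H](c3cc(OC)c4c(c3)[C@H](CO[Si](C)(C)C(C)(C)C)[C@H](c3ccc(O[Si](C(C)C)(C(C)C)C(C)C)c(OC)c3)O4)[C@H](CO[Si](C)(C)C(C)(C)C)C2=O)ccc1O[Si](C(C)C)(C(C)C)C(C)C | intermediate
24 | (2S,4S,5S) all-cis keto diol (4-epimer of 25) | COc1cc(C[C@@H]2O[C@H](c3cc(OC)c4c(c3)[C@H](CO)[C@H](c3ccc(O[Si](C(C)C)(C(C)C)C(C)C)c(OC)c3)O4)[C@H](CO)C2=O)ccc1O[Si](C(C)C)(C(C)C)C(C)C | intermediate
25 | (2S,4R,5S) 2,5-cis 4,5-trans keto diol | COc1cc(C[C@@H]2O[C@H](c3cc(OC)c4c(c3)[C@H](CO)[C@H](c3ccc(O[Si](C(C)C)(C(C)C)C(C)C)c(OC)c3)O4)[C@@H](CO)C2=O)ccc1O[Si](C(C)C)(C(C)C)C(C)C | intermediate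
26 | (2S,3S,4S,5S) bis-TIPS triol | COc1cc(C[C@@H]2O[C@H](c3cc(OC)c4c(c3)[C@H](CO)[C@H](c3ccc(O[Si](C(C)C)(C(C)C)C(C)C)c(OC)c3)O4)[C@@H](CO)[C@@H]2O)ccc1O[Si](C(C)C)(C(C)C)C(C)C | intermediate
27 | CNP0179668.1 | COc1cc(C[C@@H]2O[C@H](c3cc(OC)c4c(c3)[C@H](CO)[C@H](c3ccc(O)c(OC)c3)O4)[C@@H](CO)[C@@H]2O)ccc1O | target

Total step count: 17.
Longest linear sequence: 13 steps (steps 5 to 17: 9, 10, 11, 13, 14, 16, 17, 18, 19, 21, 22, 25, 26, 27).

Steps most likely to fail

1. Step 14 (key step).
- The 5-endo closure may be too slow, so that the oxocarbenium ion sheds the aldehyde or is captured by the electron-rich benzyl ring.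
- The alkyne may undergo hydroarylation, or the alkoxy transfer may take the 6-endo course.
- The facial selectivity at C5 may be poor.

The fallback uses known reactions only. It sets out from 8 and 19 and comes back at 23. It makes C4-C5 by a carbonyl addition and O1-C5 afterwards. Alcohol 8 undergoes hydroxyl-directed trans-hydroalumination with NaAlH2(OCH2CH2OMe)2 in THF at 0 °C, and the alkenylalane is quenched with I2 at −78 °C. This places iodine on C4, cis to C2, and gives the (2S,3Z)-4-iodoalkenol F1. Acetal 19 is hydrolysed (PPTS, acetone-H2O, rt) to the DBF-TBS carbaldehyde F2. A Nozaki-Hiyama-Kishi coupling of F1 with F2 (CrCl2 as the divalent chromium source, catalytic NiCl2, DMF, rt) tolerates the free hydroxyl group and gives the (Z)-ene-1,4-diol F3 as C5 epimers. Catalytic camphorsulfonic acid in CH2Cl2 at 0 °C ionises the benzylic and allylic C5-OH, and the C2 hydroxyl closes O1-C5 to the 2,5-cis-2,5-dihydrofuran F4. The C5-O1 bond re-ionises under the same acid, so any trans isomer can be separated and resubmitted. Hydroboration-oxidation (BH3·THF, then NaBO3·4H2O) from the face opposite the two ring substituents puts the hydroxyl group on the less substituted C3 and gives the (2S,3R,4R,5S)-oxolan-3-ol F5. Dess-Martin oxidation of F5 delivers 23, which is carried through the acid and acetate stages of step 15.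

2. Step 9.
- Oxidative addition and palladation next to the ortho-benzyloxy group of an electron-rich iodide may be sluggish.
- Palladium may meanwhile decompose the diazo compounds by carbene dimerisation.

The fallback sets out from 14 and comes back at 16. It installs the carbon chain first and the diazo group second. A Negishi-type coupling of 14 with the Reformatsky reagent BrZnCH2CO2Et (Pd(dba)2, P(t-Bu)3, THF, rt) gives the ethyl arylacetate F6. Regitz diazo transfer (4-acetamidobenzenesulfonyl azide, DBU, MeCN, 0 °C to rt) then converts its activated CH2 into the diazo ester 16.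

3. Step 13.
- Residual silyl triflate may silylate the alcohol.
- Displacement by the hindered secondary alcohol may be slow.
- A second exchange or hydrolysis may occur during isolation.

The fallback sets out from 19 and 8 and comes back at 21. The electrophile is prepared as a discrete reagent, and the alcohol is then alkylated as in an alkoxymethyl protection. Acetal 19 is treated with acetyl chloride and catalytic ZnCl2 in toluene at 0 °C to give the alpha-chlorobenzyl methyl ether F7. Alcohol 8 and i-Pr2NEt are then added in CH2Cl2 at 0 °C to give 21.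

Further compounds
F1 | step 14 | (2S,3Z)-5-(tert-butyldimethylsilyloxy)-4-iodo-1-[3-methoxy-4-(triisopropylsilyloxy)phenyl]pent-3-en-2-ol | COc1cc(C[C@H](O)/C=C(\I)CO[Si](C)(C)C(C)(C)C)ccc1O[Si](C(C)C)(C(C)C)C(C)C
F2 | step 14 | (2R,3R)-cis-3-(TBS-oxymethyl)-7-methoxy-2-[3-methoxy-4-(triisopropylsilyloxy)phenyl]-2,3-dihydro-1-benzofuran-5-carbaldehyde | O=Cc1cc(OC)c2c(c1)[C@H](CO[Si](C)(C)C(C)(C)C)[C@H](c1ccc(O[Si](C(C)C)(C(C)C)C(C)C)c(OC)c1)O2
F3 | step 14 | (Z)-ene-1,4-diol (C2 S, C5 as both epimers) | COc1cc(C[C@H](O)/C=C(CO[Si](C)(C)C(C)(C)C)\C(O)c2cc(OC)c3c(c2)[C@H](CO[Si](C)(C)C(C)(C)C)[C@H](c2ccc(O[Si](C(C)C)(C(C)C)C(C)C)c(OC)c2)O3)ccc1O[Si](C(C)C)(C(C)C)C(C)C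
F4 | step 14 | (2S,5R)-2,5-cis-2,5-dihydrofuran lacking the 3-methoxy group | COc1cc(C[C@@H]2O[C@H](c3cc(OC)c4c(c3)[C@H](CO[Si](C)(C)C(C)(C)C)[C@H](c3ccc(O[Si](C(C)C)(C(C)C)C(C)C)c(OC)c3)O4)C(CO[Si](C)(C)C(C)(C)C)=C2)ccc1O[Si](C(C)C)(C(C)C)C(C)C
F5 | step 14 | (2S,3R,4R,5S)-oxolan-3-ol (3-OH trans to benzyl, 4-CH2OTBS cis to aryl) | COc1cc(C[C@@H]2O[C@H](c3cc(OC)c4c(c3)[C@H](CO[Si](C)(C)C(C)(C)C)[C@H](c3ccc(O[Si](C(C)C)(C(C)C)C(C)C)c(OC)c3)O4)[C@H](CO[Si](C)(C)C(C)(C)C)[C@H]2O)ccc1O[Si](C(C)C)(C(C)C)C(C)C
F6 | step 9 | ethyl 2-[5-(dimethoxymethyl)-3-methoxy-2-{[3-methoxy-4-(triisopropylsilyloxy)benzyl]oxy}phenyl]acetate | COc1cc(C(OC)OC)cc(CC(=O)OCC)c1OCc1ccc(O[Si](C(C)C)(C(C)C)C(C)C)c(OC)c1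
F7 | step 13 | chloro(methoxy)methyl derivative of the DBF-TBS unit (alpha-chloro ether, both epimers) | COC(Cl)c1cc(OC)c2c(c1)[C@H](CO[Si](C)(C)C(C)(C)C)[C@H](c1ccc(O[Si](C(C)C)(C(C)C)C(C)C)c(OC)c1)O2
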